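## Analysis of the target

The target 17 is a carbon–carbon linked biflavonoid. A 5-hydroxy-7-methoxyflavone is bonded through C3' of its B ring (the linking ring, a 4'-phenol) to C3 of a 5,7,4'-trihydroxyflavanone (ring A phloroglucinol-type, ring C dihydropyranone, ring B 4-hydroxyphenyl). The only stereocentres are C2 (S) and C3 (R) of ring C; they are adjacent and the two aryl groups are trans, which is the diequatorial and thermodynamically preferred arrangement. C3 is benzylic and alpha to the C4 ketone, and C2 is the beta-aryloxy carbon of that ketone. Base can therefore open ring C by a retro-oxa-Michael reaction and erase both centres, whereas simple enolisation only returns the trans isomer. Other sensitive groups are five phenols (two chelated to carbonyl groups), the flavone C2=C3 bond and the aryl ketone, so the end game has to stay neutral or mildly acidic. The difficulty is to form the hindered C3–C3' bond between two electron-rich flavonoid halves while fixing the absolute configuration at C2 and the trans relation at C3, and then to keep that information. The strategy rests on the six atoms of ring C. O1, C8a, C4a and C4 form a heterodiene that ring A can supply as an ortho-quinone methide at the aldehyde oxidation level, and C2–C3 is then the double bond of an E-stilbene that already joins ring B to the linking ring.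

## Retrosynthetic reasoning

Target 17 is first traced back to 16, in which the four phenols on the flavanone, ring B and flavone C5 are benzyl ethers and the linking-ring phenol is a benzyl carbonate. No skeletal bond is cut. All five groups fall in one neutral hydrogenolysis, so the base-sensitive ring C never meets base after the ketone exists.

16 is traced back to the 4-methoxyflavan 15 by a change of oxidation level at C4 only. The C4 methyl ether is a masked ketone; the forward step must remove the C4 hydrogen oxidatively without touching C2–H or C3–H. The C4 stereocentre of 15 disappears here, so its configuration is irrelevant.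

15 is cut at O1–C2 and at C3–C4 into the salicylaldehyde acetal 13 (reacting through ion 14) and the stilbene 10. This is the place to cut because both stereocentres lie on these two bonds and one cycloaddition then delivers ring C, the C3–aryl bond and ring B together. The E geometry of 10 encodes the trans relation. The forward reaction must give O1-to-C2 regiochemistry, trans stereochemistry and one absolute sense. Cutting C3–C3' instead would require arylation of a flavanone enolate, and cutting C2–C3 would require separate control of the two centres.

10 is traced back to the free phenol 9 (carbonate formation) and 9 to the bromoflavone 7 and the styrene 8 by a cut at the C3'–vinyl bond. The forward step is a palladium-catalysed arylation of a terminal alkene, which gives the E-alkene directly and uses a bromine already present in a commercial aldehyde.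

7 is traced back through the protected flavone 6 to the chalcone 5 (cut at O1–C2 of the flavone pyranone, oxidative cyclisation forward), and 5 to the acetophenone 2 and the aldehyde 4 (cut at the enone C=C, aldol condensation forward). 2 and 4 come from 1 and 3 by one protection each. The flavone is finished before any stereocentre exists, so its harsh conditions cost nothing.

13 is traced back to the salicylaldehyde 12 (acetal formation) and 12 to the symmetric phenol 11 by a cut at the formyl–aryl bond. The forward formylation has to go ortho to the free hydroxyl, and both ortho positions of 11 are equivalent.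

## Alternatives that were turned down

Alternative 1: The linking ring itself is cut at C2'–C3' and C1'–C6' into the dienyl ether A1 (a chromone carrying a (Z)-2-benzyloxybutadienyl group at C3) and the 2-ethynylchromone A2. The forward key step is a thermal Diels–Alder reaction followed by dehydrogenation in the same pot, giving the isoflavone–flavone hybrid A3.
- For it: the polarities match. The enol-ether carbon of A1 is the nucleophilic terminus and the distal alkyne carbon of A2 the electrophilic one, which places the oxygen para to the flavone. The step has no stereochemical demand and no cationic intermediates, so as a reaction it is more likely to work than the key step chosen here.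
- Against it: it builds a benzene ring that can be bought with all three substituents in place (compound 3). A1 is a hydrolysis-prone dienyl ether that needs several steps. A3 is flat: it lacks ring B at C2 and has neither stereocentre.
- What remains after A3: ring B would have to be added by an enantioselective conjugate arylation of a 3-arylchromone in the presence of a second pyranone, with controlled protonation at C3. That is harder than the problem the cycloaddition solved.
- Comparison: the chosen strategy spends its key step on the ring that carries the stereocentres and brings in ring B, C2 and C3 at once.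

Alternative 2: The flavone pyranone is cut at C4a–C4, C4–C3 and O1–C2 into 2-iodo-5-methoxyresorcinol A4, carbon monoxide A5 and the terminal alkyne A6, a complete stereodefined flavanone with an ethynyl group on the linking ring. The forward key step uses PdCl2(PPh3)2 in a secondary amine: carbonylative coupling to an ynone and amine-assisted six-membered closure to A7.
- For it: it is highly convergent. A4 is symmetric, so either hydroxyl can close and the flavone 5-OH needs no protection. On late convergence and protecting-group economy for the flavone half it is stronger than the chosen route.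
- Against it: it leaves the real problem untouched. A6 already contains ring C, C2 and C3 and would have to be made first by chemistry at least as demanding as the whole chosen route, with an alkyne that is not innocent toward cations or hydrogenation.
- Risk in the key step: the base-sensitive flavanone is heated in an amine under A5, conditions that open ring C by retro-oxa-Michael reaction and erase both centres. The electron-rich A4 adds slowly to zerovalent palladium, and five-membered closure to an aurone competes.
- Comparison: in the chosen route the flavone is made by robust chemistry while nothing can epimerise, and the stereocentres appear three steps from the end and then see only an oxidant and hydrogen.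

Alternative 3: Ring C is cut at C2–C3. The precursor is the diazoketone A8, with the diazo carbon (C3) between the C4 carbonyl and the linking ring, and with two equivalent ortho 4-benzyloxybenzyl ethers on ring A. In the forward key step Rh2(PTTL)4, of the enantiomeric series that gives the drawn configuration, forms a rhodium carbene that inserts into a benzylic C–H bond of one ether, closing ring C with the ketone in place; equilibration at C3 gives trans A9.
- For it: enantioselective intramolecular C–H insertion into ether-activated benzylic positions with chiral dirhodium carboxylates is established chemistry. On precedent for the stereo-determining event it is stronger than the ion-pair cycloaddition chosen here, and it needs no redox adjustment at C4.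
- Against it: the ether oxygen sits five atoms from the carbene. Oxonium ylide formation and [1,2]-shift of the 4-alkoxybenzyl group (an excellent migrating group) would compete with six-membered C–H insertion, and several arenes are open to carbene addition.
- Step economy: A8 needs a linear build-up of a deoxybenzoin with three kinds of protecting group and a diazo transfer. The silyl ether of A9 must then be removed with a fluoride source basic enough to threaten ring C.
- Comparison: the chosen strategy joins two short fragments, forms both ring C bonds in one step and ends with a single neutral deprotection. It pays with a stereo-determining step of weaker precedent.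

Key step: step 9

Remark: the sense of induction of the chiral acid in step 9 cannot be predicted with confidence; the catalyst enantiomer to be used is the one with which 15 predominates.

Remark: compounds 1, 3, 8 and 11 are taken to be commercially available.

## Route

Step 1
Reactants: 1 1-(2,6-dihydroxy-4-methoxyphenyl)ethan-1-one
Product: 2 1-[2-(benzyloxy)-6-hydroxy-4-methoxyphenyl]ethan-1-one
Conditions: BnBr (1.05 equiv), K2CO3, acetone, reflux
Reagents that add atoms: benzyl bromide, BrCc1ccccc1
Why: Williamson ether synthesis; 1 is symmetric, and after the first alkylation the remaining hydroxyl is chelated to the ketone and far less nucleophilic, so the mono-ether should predominate.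

Step 2
Reactants: 3 3-bromo-4-hydroxybenzaldehyde
Product: 4 3-bromo-4-(methoxymethoxy)benzaldehyde
Conditions: MOMCl, iPr2NEt, CH2Cl2, 0 °C to rt
Reagents that add atoms: chloromethyl methyl ether, COCCl
Why: O-alkylation of the acidic phenol; the base-stable methoxymethyl ether keeps the aldehyde electrophilic in step 3 (a phenoxide would deactivate it) and is removed by acid before the acid-sensitive stilbene exists.

Step 3
Reactants: 2 1-[2-(benzyloxy)-6-hydroxy-4-methoxyphenyl]ethan-1-one; 4 3-bromo-4-(methoxymethoxy)benzaldehyde
Product: 5 (E)-1-[2-(benzyloxy)-6-hydroxy-4-methoxyphenyl]-3-[3-bromo-4-(methoxymethoxy)phenyl]prop-2-en-1-one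
Conditions: KOH (50% aq.), EtOH, rt
Reagents that add atoms: none
Why: Claisen–Schmidt condensation; the aldol adduct dehydrates by an E1cB path to the E-enone, and any flavanone formed by closure of 5 converges on the same flavone in step 4.

Step 4
Reactants: 5 (E)-1-[2-(benzyloxy)-6-hydroxy-4-methoxyphenyl]-3-[3-bromo-4-(methoxymethoxy)phenyl]prop-2-en-1-one
Product: 7 5-(benzyloxy)-2-(3-bromo-4-hydroxyphenyl)-7-methoxy-4H-chromen-4-one, via MOM-protected flavone 6 (not isolated)
Conditions: I2 (10 mol%), DMSO, 120 °C; then 3 M HCl, MeOH/THF, 50 °C
Reagents that add atoms: none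
Why: Iodine-catalysed oxidative cyclisation of a 2'-hydroxychalcone (oxa-Michael closure, alpha-iodination, loss of HI, reoxidation of HI by DMSO), then acid methanolysis of the methoxymethyl ether; partial loss of that group during the cyclisation is harmless because both species end as 7.

Step 5
Reactants: 7 5-(benzyloxy)-2-(3-bromo-4-hydroxyphenyl)-7-methoxy-4H-chromen-4-one; 8 1-(benzyloxy)-4-vinylbenzene
Product: 9 5-(benzyloxy)-2-{3-[(E)-2-(4-benzyloxyphenyl)ethenyl]-4-hydroxyphenyl}-7-methoxy-4H-chromen-4-one
Conditions: Pd(OAc)2 (5 mol%), P(o-tol)3 (12 mol%), Et3N, DMF, 100 °C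
Reagents that add atoms: none
Why: Mizoroki–Heck reaction; the aryl bromide, activated by the para chromonyl group, adds to zerovalent palladium, insertion occurs at the terminal carbon of 8 and syn beta-hydride elimination gives the E-stilbene; free ortho-bromophenols are tolerated in this coupling.

Step 6
Reactants: 9 5-(benzyloxy)-2-{3-[(E)-2-(4-benzyloxyphenyl)ethenyl]-4-hydroxyphenyl}-7-methoxy-4H-chromen-4-one
Product: 10 benzyl 2-[(E)-2-(4-benzyloxyphenyl)ethenyl]-4-[5-(benzyloxy)-7-methoxy-4-oxo-4H-chromen-2-yl]phenyl carbonate
Conditions: CbzCl, Et3N, DMAP (cat.), CH2Cl2, 0 °C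
Reagents that add atoms: benzyl chloroformate, O=C(Cl)OCc1ccccc1
Why: O-acylation of the only free phenol; the carbonate makes this oxygen a weak donor and a non-nucleophile for step 9 and is removed together with the benzyl ethers in step 11.

Step 7
Reactants: 11 3,5-bis(benzyloxy)phenol
Product: 12 2,4-bis(benzyloxy)-6-hydroxybenzaldehyde
Conditions: MgCl2, Et3N, (CH2O)n, MeCN, reflux; aq. HCl work-up
Reagents that add atoms: paraformaldehyde (as formaldehyde), C=O
Why: Magnesium-mediated ortho-formylation of a phenol (Casnati–Skattebøl reaction); the magnesium phenoxide delivers formaldehyde only to the ortho position, the two ortho positions of 11 are equivalent, and a second formaldehyde oxidises the benzylic alkoxide to the aldehyde.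

Step 8
Reactants: 12 2,4-bis(benzyloxy)-6-hydroxybenzaldehyde
Product: 13 3,5-bis(benzyloxy)-2-(dimethoxymethyl)phenol
Conditions: HC(OMe)3, MeOH, CSA (cat.), rt; Et3N quench, concentrate, use crude at once
Reagents that add atoms: trimethyl orthoformate, COC(OC)OC; methanol, CO
Why: Acid-catalysed acetalisation driven by the orthoformate as water scavenger; the quench with base before concentration protects the very acid-labile, electron-rich acetal, which is used without chromatography.

Step 9
Reactants: 13 3,5-bis(benzyloxy)-2-(dimethoxymethyl)phenol; 10 benzyl 2-[(E)-2-(4-benzyloxyphenyl)ethenyl]-4-[5-(benzyloxy)-7-methoxy-4-oxo-4H-chromen-2-yl]phenyl carbonate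
Product: 15 benzyl 2-[(2S,3S,4S)-5,7-bis(benzyloxy)-2-(4-benzyloxyphenyl)-4-methoxy-3,4-dihydro-2H-chromen-3-yl]-4-[5-(benzyloxy)-7-methoxy-4-oxo-4H-chromen-2-yl]phenyl carbonate, via O-methyl oxocarbenium ion 14 (not isolated)
Conditions: TRIP [3,3'-bis(2,4,6-triisopropylphenyl)-1,1'-binaphthyl-2,2'-diyl hydrogen phosphate] (10 mol%, the enantiomer that delivers the (2S,3S) product), 5 Å MS, PhMe/CH2Cl2 (2:1), −20 °C, 13 (2 equiv) added over 6 h
Reagents that add atoms: none
Why: Proposed new method: the closest known reaction types are the Brønsted-acid-catalysed [4+2] cycloaddition of salicylaldehyde acetals or ortho-quinone methides with styrenes to 2-arylchromans, and chiral-phosphoric-acid-controlled cycloadditions of ortho-quinone methides with more nucleophilic, hydrogen-bonding alkenes; an intermolecular enantioselective version with an unactivated 1,2-diarylethene is not established. The acid protonates one acetal oxygen of 13 and methanol leaves, giving 14, which is the O-protonated ortho-quinone methide of ring A, held to the chiral phosphate by ion pairing and by the phenol O–H···O=P hydrogen bond. The stilbene carbon next to the linking ring attacks C4 of 14 (C3–C4 bond) because the charge then develops on the carbon bearing the 4-benzyloxyphenyl group, and the phenol oxygen closes onto that carbon (O1–C2 bond), so ring C forms by an asynchronous inverse-electron-demand hetero-[4+2] cycloaddition of the heterodiene O1=C8a–C4a=C4 with the alkene. The 2,3-trans relation follows from suprafacial addition to the E-alkene and is also the diequatorial arrangement, so even a stepwise closure should lead to it. The C4 methoxy group is expected trans to the C3 aryl group (ring B endo over the cationic diene, all-equatorial product), but this centre is removed in step 10 and its epimer would converge. The absolute configuration at C2 and C3 is set by the chiral phosphate, which shields one face of the hydrogen-bonded diene. The step needs O1-to-C2 regioselectivity, which rests on the para-benzyloxy group of ring B against a linking ring deactivated by its chromonyl group and its carbonate; the carbonate also keeps the linking-ring oxygen from closing a five-membered ring on the C2 cation. Slow addition of 13 keeps the cation concentration low and should hold back Friedel–Crafts self-condensation of ring A.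

Step 10
Reactants: 15 benzyl 2-[(2S,3S,4S)-5,7-bis(benzyloxy)-2-(4-benzyloxyphenyl)-4-methoxy-3,4-dihydro-2H-chromen-3-yl]-4-[5-(benzyloxy)-7-methoxy-4-oxo-4H-chromen-2-yl]phenyl carbonate
Product: 16 benzyl 2-[(2S,3R)-5,7-bis(benzyloxy)-2-(4-benzyloxyphenyl)-4-oxo-3,4-dihydro-2H-chromen-3-yl]-4-[5-(benzyloxy)-7-methoxy-4-oxo-4H-chromen-2-yl]phenyl carbonate
Conditions: DDQ (1.5 equiv), CH2Cl2/pH 7 buffer (10:1), 0 °C to rt
Reagents that add atoms: water, O
Why: DDQ oxidation of a benzylic methyl ether to a ketone: hydride is taken from C4–H, which is activated by the methoxy group and the dioxygenated ring A and is axial in the all-trans isomer, water adds to the oxocarbenium ion and methanol is lost. C2–H, flanked only by an aryl ether oxygen and a mono-alkoxy arene, is much less hydridic; C2 and C3 keep their geometry, and the C3 descriptor changes from S to R only because C4 gains priority.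

Step 11
Reactants: 16 benzyl 2-[(2S,3R)-5,7-bis(benzyloxy)-2-(4-benzyloxyphenyl)-4-oxo-3,4-dihydro-2H-chromen-3-yl]-4-[5-(benzyloxy)-7-methoxy-4-oxo-4H-chromen-2-yl]phenyl carbonate
Product: 17 (2S,3R)-5,7-dihydroxy-3-[2-hydroxy-5-(5-hydroxy-7-methoxy-4-oxo-4H-chromen-2-yl)phenyl]-2-(4-hydroxyphenyl)-2,3-dihydro-4H-chromen-4-one
Conditions: H2 (1 atm), 10% Pd/C, EtOAc/MeOH, rt
Reagents that add atoms: none
Why: Catalytic hydrogenolysis of four benzyl ethers and of the benzyl carbonate (which gives the phenol, toluene and CO2) under neutral conditions, so ring C cannot open and C2 and C3 are retained; the methyl ether is untouched.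

## Compound list

1 | 1-(2,6-dihydroxy-4-methoxyphenyl)ethan-1-one | CC(=O)c1c(O)cc(OC)cc1O | starting material
2 | 1-[2-(benzyloxy)-6-hydroxy-4-methoxyphenyl]ethan-1-one | CC(=O)c1c(O)cc(OC)cc1OCc1ccccc1 | intermediate
3 | 3-bromo-4-hydroxybenzaldehyde | O=Cc1ccc(O)c(Br)c1 | starting material
4 | 3-bromo-4-(methoxymethoxy)benzaldehyde | COCOc1ccc(C=O)cc1Br | intermediate
5 | (E)-1-[2-(benzyloxy)-6-hydroxy-4-methoxyphenyl]-3-[3-bromo-4-(methoxymethoxy)phenyl]prop-2-en-1-one | COCOc1ccc(/C=C/C(=O)c2c(O)cc(OC)cc2OCc2ccccc2)cc1Br | intermediate
6 | 5-(benzyloxy)-2-[3-bromo-4-(methoxymethoxy)phenyl]-7-methoxy-4H-chromen-4-one (not isolated) | COCOc1ccc(-c2cc(=O)c3c(OCc4ccccc4)cc(OC)cc3o2)cc1Br | intermediate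
7 | 5-(benzyloxy)-2-(3-bromo-4-hydroxyphenyl)-7-methoxy-4H-chromen-4-one | COc1cc(OCc2ccccc2)c2c(=O)cc(-c3ccc(O)c(Br)c3)oc2c1 | intermediate
8 | 1-(benzyloxy)-4-vinylbenzene | C=Cc1ccc(OCc2ccccc2)cc1 | starting material
9 | 5-(benzyloxy)-2-{3-[(E)-2-(4-benzyloxyphenyl)ethenyl]-4-hydroxyphenyl}-7-methoxy-4H-chromen-4-one | COc1cc(OCc2ccccc2)c2c(=O)cc(-c3ccc(O)c(/C=C/c4ccc(OCc5ccccc5)cc4)c3)oc2c1 | intermediate
10 | benzyl 2-[(E)-2-(4-benzyloxyphenyl)ethenyl]-4-[5-(benzyloxy)-7-methoxy-4-oxo-4H-chromen-2-yl]phenyl carbonate | COc1cc(OCc2ccccc2)c2c(=O)cc(-c3ccc(OC(=O)OCc4ccccc4)c(/C=C/c4ccc(OCc5ccccc5)cc4)c3)oc2c1 | intermediate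
11 | 3,5-bis(benzyloxy)phenol | Oc1cc(OCc2ccccc2)cc(OCc2ccccc2)c1 | starting material
12 | 2,4-bis(benzyloxy)-6-hydroxybenzaldehyde | O=Cc1c(O)cc(OCc2ccccc2)cc1OCc1ccccc1 | intermediate
13 | 3,5-bis(benzyloxy)-2-(dimethoxymethyl)phenol | COC(OC)c1c(O)cc(OCc2ccccc2)cc1OCc1ccccc1 | intermediate
14 | (E)-{[2,4-bis(benzyloxy)-6-hydroxyphenyl]methylidene}(methyl)oxonium, the O-protonated ortho-quinone methide of ring A, ion-paired with the chiral phosphate (cation shown; not isolated) | C/[O+]=C/c1c(O)cc(OCc2ccccc2)cc1OCc1ccccc1 | intermediate
15 | benzyl 2-[(2S,3S,4S)-5,7-bis(benzyloxy)-2-(4-benzyloxyphenyl)-4-methoxy-3,4-dihydro-2H-chromen-3-yl]-4-[5-(benzyloxy)-7-methoxy-4-oxo-4H-chromen-2-yl]phenyl carbonate (2,3-trans, 3,4-trans) | COc1cc(OCc2ccccc2)c2c(=O)cc(-c3ccc(OC(=O)OCc4ccccc4)c([C@H]4[C@H](OC)c5c(OCc6ccccc6)cc(OCc6ccccc6)cc5O[C@@H]4c4ccc(OCc5ccccc5)cc4)c3)oc2c1 | intermediate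
16 | benzyl 2-[(2S,3R)-5,7-bis(benzyloxy)-2-(4-benzyloxyphenyl)-4-oxo-3,4-dihydro-2H-chromen-3-yl]-4-[5-(benzyloxy)-7-methoxy-4-oxo-4H-chromen-2-yl]phenyl carbonate | COc1cc(OCc2ccccc2)c2c(=O)cc(-c3ccc(OC(=O)OCc4ccccc4)c([C@H]4C(=O)c5c(OCc6ccccc6)cc(OCc6ccccc6)cc5O[C@@H]4c4ccc(OCc5ccccc5)cc4)c3)oc2c1 | intermediate
17 | (2S,3R)-5,7-dihydroxy-3-[2-hydroxy-5-(5-hydroxy-7-methoxy-4-oxo-4H-chromen-2-yl)phenyl]-2-(4-hydroxyphenyl)-2,3-dihydro-4H-chromen-4-one | COc1cc(O)c2c(=O)cc(-c3ccc(O)c([C@H]4C(=O)c5c(O)cc(O)cc5O[C@@H]4c4ccc(O)cc4)c3)oc2c1 | target

## Step count and least certain steps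

Total step count: 11. Longest linear sequence: 8 steps (step 1 or 2, then steps 3, 4, 5, 6, 9, 10, 11). The ring A branch (steps 7 and 8) joins at step 9.

Step 9 (key step, proposed new method).
- What may go wrong:
  - Friedel–Crafts self-condensation of the cation with the very electron-rich ring A of the acetal or of the product may outrun attack by the weakly nucleophilic stilbene.
  - Facial discrimination may be poor, because the stilbene has no hydrogen-bond donor to anchor it to the phosphate.
  - The basic pyranone carbonyl of 10 may buffer the acid.
  - The C4 ether of the product may re-ionise and eliminate.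
- Fallback (known chemistry): it sets out from 10 and 13. The cycloaddition is run without asymmetric induction with TfOH (5 mol%) in CH2Cl2 at −40 °C, the established achiral form of this reaction type. This should give 15 together with its enantiomer, the (2R,3R,4R)-4-methoxyflavan F1. The mixture is oxidised as in step 10 to 16 and its enantiomer, the (2R,3S)-flavanone F2. The two are separated by preparative HPLC on a chiral stationary phase, and the route is rejoined at 16.

Step 10.
- What may go wrong: the C4 oxocarbenium ion may lose the C3 proton to give the enol ether, with further dehydrogenation to the 3-arylchromone, which would destroy both stereocentres. Hydride abstraction at C2 may compete.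
- Fallback: it sets out from 15. The C4 methyl ether is solvolysed with aqueous TFA in THF at 0 °C to the (2S,3S,4S)-flavan-4-ol F3 (either C4 epimer serves). F3 is oxidised with Dess–Martin periodinane (NaHCO3, CH2Cl2), coming back at 16.

Step 8.
- What may go wrong: the acetal may revert to the aldehyde or self-condense during concentration and transfer, because loss of methanol from it is very easy.
- Fallback: it sets out from 12 and 10. The acetal is never handled; it is generated in the reaction flask from 12 and HC(OMe)3 under the acid of step 9 in the presence of 10 (the known three-component form of the chroman synthesis) and consumed as it forms. The route is rejoined at 15. No compound outside the list is made (F0).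

Step 4.
- What may go wrong: hydrogen iodide at 120 °C may remove the benzyl group peri to the carbonyl or iodinate an electron-rich ring.
- Fallback: it sets out from 5 and avoids iodine. Base-mediated oxa-Michael closure (NaOAc, EtOH, reflux) gives the racemic flavanone F4. Dehydrogenation with DDQ in dioxane at reflux gives 6, now isolated, and the acid methanolysis of step 4 leads back to 7.

Step 11.
- What may go wrong: over-reduction, namely saturation of the flavone C2=C3 bond, hydrogenolysis of the benzylic C2–O1 bond of ring C, or reduction of the C4 ketone.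
- Fallback: it sets out from 16 and is non-reductive. BCl3 with pentamethylbenzene as benzyl-cation scavenger in CH2Cl2 at −78 °C should cleave the benzyl ethers and the benzyl carbonate while leaving the methyl ether, which is not peri to a carbonyl group. This gives 17 directly. No compound outside the list is made (F0).

## Further compounds

F1 | step 9 | benzyl 2-[(2R,3R,4R)-5,7-bis(benzyloxy)-2-(4-benzyloxyphenyl)-4-methoxy-3,4-dihydro-2H-chromen-3-yl]-4-[5-(benzyloxy)-7-methoxy-4-oxo-4H-chromen-2-yl]phenyl carbonate (enantiomer of 15) | COc1cc(OCc2ccccc2)c2c(=O)cc(-c3ccc(OC(=O)OCc4ccccc4)c([C@@H]4[C@@H](OC)c5c(OCc6ccccc6)cc(OCc6ccccc6)cc5O[C@H]4c4ccc(OCc5ccccc5)cc4)c3)oc2c1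
F2 | step 9 | benzyl 2-[(2R,3S)-5,7-bis(benzyloxy)-2-(4-benzyloxyphenyl)-4-oxo-3,4-dihydro-2H-chromen-3-yl]-4-[5-(benzyloxy)-7-methoxy-4-oxo-4H-chromen-2-yl]phenyl carbonate (enantiomer of 16) | COc1cc(OCc2ccccc2)c2c(=O)cc(-c3ccc(OC(=O)OCc4ccccc4)c([C@@H]4C(=O)c5c(OCc6ccccc6)cc(OCc6ccccc6)cc5O[C@H]4c4ccc(OCc5ccccc5)cc4)c3)oc2c1
F3 | step 10 | benzyl 2-[(2S,3S,4S)-5,7-bis(benzyloxy)-2-(4-benzyloxyphenyl)-4-hydroxy-3,4-dihydro-2H-chromen-3-yl]-4-[5-(benzyloxy)-7-methoxy-4-oxo-4H-chromen-2-yl]phenyl carbonate | COc1cc(OCc2ccccc2)c2c(=O)cc(-c3ccc(OC(=O)OCc4ccccc4)c([C@H]4[C@H](O)c5c(OCc6ccccc6)cc(OCc6ccccc6)cc5O[C@@H]4c4ccc(OCc5ccccc5)cc4)c3)oc2c1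
F0 | step 8 | none | none
F4 | step 4 | racemic 5-(benzyloxy)-2-[3-bromo-4-(methoxymethoxy)phenyl]-7-methoxy-2,3-dihydro-4H-chromen-4-one | COCOc1ccc(C2CC(=O)c3c(OCc4ccccc4)cc(OC)cc3O2)cc1Br
F0 | step 11 | none | none
A1 | alternative 1 | 5,7-bis(benzyloxy)-3-[(1Z)-2-(benzyloxy)buta-1,3-dien-1-yl]-4H-chromen-4-one | C=C/C(OCc1ccccc1)=C/c1coc2cc(OCc3ccccc3)cc(OCc3ccccc3)c2c1=O
A2 | alternative 1 | 5-(benzyloxy)-2-ethynyl-7-methoxy-4H-chromen-4-one | C#Cc1cc(=O)c2c(OCc3ccccc3)cc(OC)cc2o1
A3 | alternative 1 | 5-(benzyloxy)-2-{4-(benzyloxy)-3-[5,7-bis(benzyloxy)-4-oxo-4H-chromen-3-yl]phenyl}-7-methoxy-4H-chromen-4-one | COc1cc(OCc2ccccc2)c2c(=O)cc(-c3ccc(OCc4ccccc4)c(-c4coc5cc(OCc6ccccc6)cc(OCc6ccccc6)c5c4=O)c3)oc2c1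
A4 | alternative 2 | 2-iodo-5-methoxybenzene-1,3-diol | COc1cc(O)c(I)c(O)c1
A5 | alternative 2 | carbon monoxide | [C-]#[O+]
A6 | alternative 2 | (2S,3R)-5,7-bis(benzyloxy)-3-[2-(benzyloxy)-5-ethynylphenyl]-2-(4-benzyloxyphenyl)-2,3-dihydro-4H-chromen-4-one | C#Cc1ccc(OCc2ccccc2)c([C@H]2C(=O)c3c(OCc4ccccc4)cc(OCc4ccccc4)cc3O[C@@H]2c2ccc(OCc3ccccc3)cc2)c1
A7 | alternative 2 | (2S,3R)-5,7-bis(benzyloxy)-3-[2-(benzyloxy)-5-(5-hydroxy-7-methoxy-4-oxo-4H-chromen-2-yl)phenyl]-2-(4-benzyloxyphenyl)-2,3-dihydro-4H-chromen-4-one | COc1cc(O)c2c(=O)cc(-c3ccc(OCc4ccccc4)c([C@H]4C(=O)c5c(OCc6ccccc6)cc(OCc6ccccc6)cc5O[C@@H]4c4ccc(OCc5ccccc5)cc4)c3)oc2c1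
A8 | alternative 3 | 1-{4-(benzyloxy)-2,6-bis[(4-benzyloxybenzyl)oxy]phenyl}-2-{5-[5-(benzyloxy)-7-methoxy-4-oxo-4H-chromen-2-yl]-2-[(tert-butyldimethylsilyl)oxy]phenyl}-2-diazoethan-1-one | COc1cc(OCc2ccccc2)c2c(=O)cc(-c3ccc(O[Si](C)(C)C(C)(C)C)c(C(=[N+]=[N-])C(=O)c4c(OCc5ccc(OCc6ccccc6)cc5)cc(OCc5ccccc5)cc4OCc4ccc(OCc5ccccc5)cc4)c3)oc2c1
A9 | alternative 3 | (2S,3R)-7-(benzyloxy)-5-[(4-benzyloxybenzyl)oxy]-3-{5-[5-(benzyloxy)-7-methoxy-4-oxo-4H-chromen-2-yl]-2-[(tert-butyldimethylsilyl)oxy]phenyl}-2-(4-benzyloxyphenyl)-2,3-dihydro-4H-chromen-4-one | COc1cc(OCc2ccccc2)c2c(=O)cc(-c3ccc(O[Si](C)(C)C(C)(C)C)c([C@H]4C(=O)c5c(OCc6ccc(OCc7ccccc7)cc6)cc(OCc6ccccc6)cc5O[C@@H]4c4ccc(OCc5ccccc5)cc4)c3)oc2c1
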